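**Retrosynthetic overview**
1. The last bond made is the depside aryl ester C(=O)–O. It joins a benzyl-protected orsellinic acid (A ring) to the free 4-OH of benzyl 2-heptyl-4,6-dihydroxybenzoate (B ring). One hydrogenolysis then removes all three benzyl groups.
2. The B-ring benzyl ester comes from the methyl resorcylate, which comes from oxidative aromatisation of a 6-heptylcyclohexane-1,3-dione-carboxylate.
3. That dione comes from the key C–C bond: intermolecular Michael addition of dimethyl malonate to (E)-undec-3-en-2-one. An intramolecular Claisen closure follows in the same flask, and this is the only ring built in the route.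
4. The enone comes from octanal and the acetonyl ylide.
5. The A ring is bought as methyl orsellinate and only needs O-benzylation and saponification.

Assumption: the target has no stereocentre and is achiral, so no enantiocontrol is needed. The stereocentres of racemic 5–7 are erased on aromatisation, and the only stereodescriptor in the route is the E alkene of 3.

**Step 1**
Reactants: 1 octanal; 2 1-(triphenyl-λ5-phosphanylidene)propan-2-one
Product: 3 (E)-undec-3-en-2-one
Conditions: 2 (1.1 equiv), CH2Cl2, 40 °C, 24 h
Reagents that add atoms: none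
Why: Wittig olefination with a stabilised acyl ylide reacts cleanly with the aldehyde, avoids octanal self-aldol and gives the E-enone almost exclusively.

**Step 2**
Reactants: 3 (E)-undec-3-en-2-one; 4 dimethyl malonate
Product: 6 methyl 6-heptyl-2-hydroxy-4-oxocyclohex-2-ene-1-carboxylate (racemic), via Michael adduct 5 (not isolated)
Conditions: NaOMe (1.2 equiv), 4 (1.1 equiv), MeOH, rt then reflux, 4 h; aq. HCl
Reagents that add atoms: none
Why: Intermolecular Michael addition of the soft malonate anion to the enone β-carbon forms the key C–C bond, and the methyl-ketone enolate of 5 then closes the six-membered ring by an intramolecular Claisen (Dieckmann-type) condensation driven by the stabilised 1,3-dione enolate; the stereocentres formed are racemic and are erased in step 3.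

**Step 3**
Reactants: 6 methyl 6-heptyl-2-hydroxy-4-oxocyclohex-2-ene-1-carboxylate
Product: 8 methyl 2-heptyl-4,6-dihydroxybenzoate, via 3-bromo dione 7 (not isolated)
Conditions: Br2 (1.0 equiv), DMF, 0 °C, 1 h; then 75–80 °C, 12 h; aq. Na2S2O3
Reagents that add atoms: bromine, BrBr (its Br sits only in intermediate 7 and is gone in 8)
Why: Oxidative aromatisation by bromination–dehydrobromination, in which the enolised dione is brominated, bromine migrates under HBr, HBr is lost and tautomerisation gives the resorcylate; DMF buffers the HBr, and keeping to 80 °C or below limits ester cleavage and decarboxylation.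

**Step 4**
Reactants: 8 methyl 2-heptyl-4,6-dihydroxybenzoate
Product: 9 2-heptyl-4,6-dihydroxybenzoic acid
Conditions: KOH (6 equiv), H2O/MeOH, reflux, N2; then cold 2 M HCl, 0 °C, extraction and evaporation below 30 °C
Reagents that add atoms: potassium hydroxide, [K+].[OH-]
Why: Saponification (BAc2), in which the phenoxide-carboxylate polyanion resists decarboxylation in strong base and the free acid is liberated only in the cold.

**Step 5**
Reactants: 9 2-heptyl-4,6-dihydroxybenzoic acid
Product: 10 benzyl 2-heptyl-4,6-dihydroxybenzoate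
Conditions: BnBr (1.05 equiv), KHCO3 (1.3 equiv), DMF, rt, 18 h
Reagents that add atoms: benzyl bromide, BrCc1ccccc1
Why: SN2 alkylation of the carboxylate, selective because hydrogencarbonate deprotonates only the carboxylic acid and leaves both phenols untouched.

**Step 6**
Reactants: 11 methyl 2,4-dihydroxy-6-methylbenzoate (methyl orsellinate)
Product: 12 methyl 2,4-bis(benzyloxy)-6-methylbenzoate
Conditions: BnBr (2.5 equiv), K2CO3 (3 equiv), DMF, 60 °C, 12 h
Reagents that add atoms: benzyl bromide, BrCc1ccccc1
Why: Williamson ether synthesis, where carbonate in warm DMF is strong enough to alkylate the chelated 2-OH as well.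

**Step 7**
Reactants: 12 methyl 2,4-bis(benzyloxy)-6-methylbenzoate
Product: 13 2,4-bis(benzyloxy)-6-methylbenzoic acid
Conditions: KOH (8 equiv), DMSO/H2O 4:1, 95 °C, 6 h; then aq. HCl
Reagents that add atoms: potassium hydroxide, [K+].[OH-]
Why: Saponification of the di-ortho-substituted ester by poorly solvated hydroxide in hot DMSO, with benzyl ethers inert to base and the O-protected acid not prone to decarboxylation.

**Step 8**
Reactants: 13 2,4-bis(benzyloxy)-6-methylbenzoic acid; 10 benzyl 2-heptyl-4,6-dihydroxybenzoate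
Product: 15 benzyl 4-{[2,4-bis(benzyloxy)-6-methylbenzoyl]oxy}-2-heptyl-6-hydroxybenzoate, via mixed trifluoroacetic anhydride 14 (not isolated)
Conditions: (CF3CO)2O (4 equiv), dry toluene, rt, 4–16 h; aq. NaHCO3
Reagents that add atoms: trifluoroacetic anhydride, O=C(OC(=O)C(F)(F)F)C(F)(F)F (its CF3CO group sits only in intermediate 14 and is gone in 15)
Why: Mixed-anhydride esterification, in which the electron-rich aroyl trifluoroacetate (acylium-like) overcomes the ortho hindrance and acylates the free 4-OH, while the 2-OH is held back by its hydrogen bond to the ester carbonyl and any aryl trifluoroacetate is cleaved in the bicarbonate wash.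

**Step 9**
Reactants: 15 benzyl 4-{[2,4-bis(benzyloxy)-6-methylbenzoyl]oxy}-2-heptyl-6-hydroxybenzoate
Product: 16 4-[(2,4-dihydroxy-6-methylbenzoyl)oxy]-2-heptyl-6-hydroxybenzoic acid
Conditions: H2 (1 atm), 10% Pd/C, EtOAc, rt, 3 h
Reagents that add atoms: none
Why: Catalytic hydrogenolysis removes two benzyl ethers and the benzyl ester under neutral conditions in a non-nucleophilic solvent, so the depside ester and the decarboxylation-prone acid survive.

**Compound list**
1 | octanal | CCCCCCCC=O | starting material
2 | 1-(triphenyl-λ5-phosphanylidene)propan-2-one | CC(=O)C=P(c1ccccc1)(c1ccccc1)c1ccccc1 | starting material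
3 | (E)-undec-3-en-2-one | CCCCCCC/C=C/C(C)=O | intermediate
4 | dimethyl malonate | COC(=O)CC(=O)OC | starting material
5 | dimethyl 2-(2-oxoundecan-4-yl)propanedioate (racemic, not isolated) | CCCCCCCC(CC(C)=O)C(C(=O)OC)C(=O)OC | intermediate
6 | methyl 6-heptyl-2-hydroxy-4-oxocyclohex-2-ene-1-carboxylate (racemic, enol form of the 1,3-dione) | CCCCCCCC1CC(=O)C=C(O)C1C(=O)OC | intermediate
7 | methyl 3-bromo-6-heptyl-2-hydroxy-4-oxocyclohex-2-ene-1-carboxylate (racemic, not isolated) | CCCCCCCC1CC(=O)C(Br)=C(O)C1C(=O)OC | intermediate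
8 | methyl 2-heptyl-4,6-dihydroxybenzoate | CCCCCCCc1cc(O)cc(O)c1C(=O)OC | intermediate
9 | 2-heptyl-4,6-dihydroxybenzoic acid | CCCCCCCc1cc(O)cc(O)c1C(=O)O | intermediate
10 | benzyl 2-heptyl-4,6-dihydroxybenzoate | CCCCCCCc1cc(O)cc(O)c1C(=O)OCc1ccccc1 | intermediate
11 | methyl 2,4-dihydroxy-6-methylbenzoate (methyl orsellinate) | COC(=O)c1c(C)cc(O)cc1O | starting material
12 | methyl 2,4-bis(benzyloxy)-6-methylbenzoate | COC(=O)c1c(C)cc(OCc2ccccc2)cc1OCc1ccccc1 | intermediate
13 | 2,4-bis(benzyloxy)-6-methylbenzoic acid | OC(=O)c1c(C)cc(OCc2ccccc2)cc1OCc1ccccc1 | intermediate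
14 | 2,4-bis(benzyloxy)-6-methylbenzoic trifluoroacetic anhydride (not isolated) | O=C(OC(=O)C(F)(F)F)c1c(C)cc(OCc2ccccc2)cc1OCc1ccccc1 | intermediate
15 | benzyl 4-{[2,4-bis(benzyloxy)-6-methylbenzoyl]oxy}-2-heptyl-6-hydroxybenzoate | CCCCCCCc1cc(OC(=O)c2c(C)cc(OCc3ccccc3)cc2OCc2ccccc2)cc(O)c1C(=O)OCc1ccccc1 | intermediate
16 | 4-[(2,4-dihydroxy-6-methylbenzoyl)oxy]-2-heptyl-6-hydroxybenzoic acid (achiral) | CCCCCCCc1cc(OC(=O)c2c(C)cc(O)cc2O)cc(O)c1C(=O)O | target

**Total step count:** 9. **Longest linear sequence:** 7 (steps 1, 2, 3, 4, 5, 8, 9). Steps 6 and 7 form the convergent A-ring branch.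

**Three steps most likely to fail**

Step 3 (aromatisation: moderate yield, competing ester cleavage and decarboxylation by HBr at 80 °C). The fallback sets out from 6 and comes back at 8. In place of a one-equivalent oxidation with heating, 6 is deliberately over-brominated with Br2 (3 equiv) in AcOH at room temperature. This aromatises without heating and gives crystalline methyl 3,5-dibromo-2-heptyl-4,6-dihydroxybenzoate F1. The two aryl bromides are then removed by hydrogenolysis (H2, Pd/C, NaOAc, MeOH, rt) to give 8.

Step 4 (the free dihydroxy acid may decarboxylate during hydrolysis or work-up). The fallback sets out from 8 and comes back at 10, and it never makes the free acid 9.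
- Compound 8 is bis-protected (MOMCl, NaH, DMF, 0 °C) to methyl 2-heptyl-4,6-bis(methoxymethoxy)benzoate F2.
- F2 is saponified (KOH, DMSO/H2O, 90 °C; citric acid to pH 4–5) to 2-heptyl-4,6-bis(methoxymethoxy)benzoic acid F3. This acid has no free phenol and so cannot decarboxylate through a keto tautomer.
- F3 is alkylated (BnBr, K2CO3, DMF, rt) to benzyl 2-heptyl-4,6-bis(methoxymethoxy)benzoate F4.
- The two acetals are removed with catalytic HCl in MeOH at 40 °C, where the hindered benzyl ester does not transesterify, giving 10.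

Step 8 (hindered acid, possible 2-O- or bis-acylation). The fallback sets out from 8, uses 13 unchanged as partner and comes back at 16. The B-ring carboxyl is introduced only after the coupling.
- Compound 8 is saponified and deliberately decarboxylated in one pot (aq. NaOH, reflux; then HCl, reflux, passing through 9) to 5-heptylbenzene-1,3-diol F5.
- Vilsmeier–Haack formylation (POCl3, DMF, 0 °C to rt; aqueous hydrolysis) gives 2-heptyl-4,6-dihydroxybenzaldehyde F6. Its 2-OH is locked in an even stronger hydrogen bond, and its 4-OH is more acidic.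
- Steglich coupling of F6 with 13 (DCC, cat. DMAP, CH2Cl2, rt) gives 4-formyl-3-heptyl-5-hydroxyphenyl 2,4-bis(benzyloxy)-6-methylbenzoate F7.
- Pinnick oxidation (NaClO2, sulfamic acid, aq. dioxane, 0 °C to rt) gives 4-{[2,4-bis(benzyloxy)-6-methylbenzoyl]oxy}-2-heptyl-6-hydroxybenzoic acid F8.
- Hydrogenolysis (H2, Pd/C, EtOAc, rt) gives 16.

**Further compounds**
F1 | step 3 | methyl 3,5-dibromo-2-heptyl-4,6-dihydroxybenzoate | CCCCCCCc1c(Br)c(O)c(Br)c(O)c1C(=O)OC
F2 | step 4 | methyl 2-heptyl-4,6-bis(methoxymethoxy)benzoate | CCCCCCCc1cc(OCOC)cc(OCOC)c1C(=O)OC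
F3 | step 4 | 2-heptyl-4,6-bis(methoxymethoxy)benzoic acid | CCCCCCCc1cc(OCOC)cc(OCOC)c1C(=O)O
F4 | step 4 | benzyl 2-heptyl-4,6-bis(methoxymethoxy)benzoate | CCCCCCCc1cc(OCOC)cc(OCOC)c1C(=O)OCc1ccccc1
F5 | step 8 | 5-heptylbenzene-1,3-diol | CCCCCCCc1cc(O)cc(O)c1
F6 | step 8 | 2-heptyl-4,6-dihydroxybenzaldehyde | CCCCCCCc1cc(O)cc(O)c1C=O
F7 | step 8 | 4-formyl-3-heptyl-5-hydroxyphenyl 2,4-bis(benzyloxy)-6-methylbenzoate | CCCCCCCc1cc(OC(=O)c2c(C)cc(OCc3ccccc3)cc2OCc2ccccc2)cc(O)c1C=O
F8 | step 8 | 4-{[2,4-bis(benzyloxy)-6-methylbenzoyl]oxy}-2-heptyl-6-hydroxybenzoic acid | CCCCCCCc1cc(OC(=O)c2c(C)cc(OCc3ccccc3)cc2OCc2ccccc2)cc(O)c1C(=O)O
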